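**Plan**
- Retrosynthesis: the C4 ketone is masked as a 1,3-dithiane, then ring C is cut at the aryl ether bond O1–C8a and at C3–C4. This leaves a 2-fluoroaryl dithiane (ring A plus C4) and (R)-3,4-dimethoxystyrene oxide (ring B plus C2, C3 and O1).
- Enabling feature: C4 is an acyl carbon and can react as a dithiane carbanion. C3, C2 and O1 map onto the CH2, the CH(aryl) and the oxygen of an aryl oxirane. C8a of ring A can carry fluoride as the leaving group for that oxygen.
- Forward: the ring A piece comes from 5-fluorovanillin (Dakin oxidation, methylation, Vilsmeier formylation, thioacetalisation). The ring B epoxide comes from the α-chloroketone (CBS reduction, base closure).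
- The two pieces are joined and ring C is closed in one flask (epoxide opening, then fluoride displacement). Removal of the dithiane gives the flavanone.
- Stereochemistry: C2, the only stereocentre, is set by the catalyst-controlled ketone reduction. Its C–O bond is never broken afterwards, and the ketone stays masked until the last step so that C2 cannot be lost through a chalcone.

Key step: step 7

Assumption: atoms are numbered as in the flavanone (O1, C2, C3, C4, C4a, C5 to C8, C8a). Compound 4 is formylated by electrophilic substitution and not by ring lithiation, because deprotonation would be expected to compete at the C–H flanked by two methoxy groups.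

**Route**

Step 1
Reactants: 1 5-fluorovanillin (3-fluoro-4-hydroxy-5-methoxybenzaldehyde)
Product: 3 2-fluoro-6-methoxybenzene-1,4-diol, via aryl formate 2 (not isolated)
Conditions: H2O2 (30 % aq), NaOH, H2O, 0 °C → rt, under Ar; then HCl, Na2S2O4
Reagents that add atoms: hydrogen peroxide, OO
Why: Dakin oxidation, in which hydroperoxide adds to the aldehyde para to the phenoxide, the electron-rich aryl group migrates to oxygen and the formate 2 is saponified in the flask, as is known for vanillin itself.

Step 2
Reactants: 3 2-fluoro-6-methoxybenzene-1,4-diol
Product: 4 1-fluoro-2,3,5-trimethoxybenzene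
Conditions: MeI, K2CO3, DMF, rt, under Ar
Reagents that add atoms: iodomethane, CI
Why: Double Williamson O-methylation of the two phenoxides, run with exclusion of air because the hydroquinone is easily oxidised to the quinone.

Step 3
Reactants: 4 1-fluoro-2,3,5-trimethoxybenzene
Product: 6 2-fluoro-3,4,6-trimethoxybenzaldehyde, via iminium chloride 5 (not isolated)
Conditions: POCl3, DMF, 0 → 70 °C; then ice–H2O
Reagents that add atoms: N,N-dimethylformamide, CN(C)C=O; water, O
Why: Vilsmeier–Haack formylation, in which the chloroiminium electrophile should attack C6 of 4 (para to the 3-methoxy group, ortho to the 5-methoxy group, flanked only by the small fluorine) in preference to C4 (between two methoxy groups, no para donor), and hydrolysis of iminium 5 then gives the aldehyde.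

Step 4
Reactants: 6 2-fluoro-3,4,6-trimethoxybenzaldehyde; 7 propane-1,3-dithiol
Product: 8 2-(2-fluoro-3,4,6-trimethoxyphenyl)-1,3-dithiane
Conditions: BF3·OEt2 (20 mol %), CH2Cl2, 0 °C → rt
Reagents that add atoms: none
Why: Lewis-acid-catalysed thioacetalisation of an electron-rich benzaldehyde, which turns the formyl carbon into the acyl-anion equivalent needed for C4.

Step 5
Reactants: 9 2-chloro-1-(3,4-dimethoxyphenyl)ethan-1-one
Product: 10 (1R)-2-chloro-1-(3,4-dimethoxyphenyl)ethan-1-ol
Conditions: (R)-tetrahydro-1-methyl-3,3-diphenyl-1H,3H-pyrrolo[1,2-c][1,3,2]oxazaborole (the R-configured methyl CBS catalyst, C18H20BNO, 10 mol %), BH3·SMe2, THF, 0 °C; then MeOH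
Reagents that add atoms: none
Why: Corey–Bakshi–Shibata reduction, in which the ketone binds to the ring boron with the aryl group as the large substituent turned away from the B-methyl group and the coordinated borane delivers hydride to the Si face, which should give the R chlorohydrin (the S catalyst is the one that leads to S 2-chloro-1-arylethanols) and so sets the carbon that becomes C2.

Step 6
Reactants: 10 (1R)-2-chloro-1-(3,4-dimethoxyphenyl)ethan-1-ol
Product: 11 (2R)-2-(3,4-dimethoxyphenyl)oxirane
Conditions: NaH, THF, 0 °C → rt; filtered, concentrated cold, used without chromatography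
Reagents that add atoms: none
Why: Intramolecular Williamson etherification (3-exo-tet) of the chlorohydrin alkoxide, which leaves the C–O bond of the stereocentre intact so that R is retained, run aprotically because this donor-substituted styrene oxide would solvolyse at the benzylic carbon in protic or acidic media.

Step 7
Reactants: 8 2-(2-fluoro-3,4,6-trimethoxyphenyl)-1,3-dithiane; 11 (2R)-2-(3,4-dimethoxyphenyl)oxirane
Product: 14 (2S)-2-(3,4-dimethoxyphenyl)-5,7,8-trimethoxyspiro[chromane-4,2'-[1,3]dithiane], via lithiodithiane 12 (not isolated), via lithium alkoxide 13 (not isolated)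
Conditions: n-BuLi, THF, −78 → −20 °C; DMPU, then 11, −78 °C → rt; then KN(SiMe3)2, 60 °C; aq NH4Cl
Reagents that add atoms: none
Why: Proposed new method: n-BuLi removes the doubly sulfur-stabilised benzylic proton of 8, the bulky tertiary carbanion 12 opens the oxirane of 11 by SN2 attack at the unsubstituted CH2 with release of ring strain (C3–C4 bond), and the alkoxide 13, activated by potassium and DMPU, then adds to the fluorine-bearing C8a and expels fluoride through a Meisenheimer-type transition state (O1–C8a bond); the closest known reactions are the opening of terminal epoxides by 2-aryl-2-lithio-1,3-dithianes and the base-mediated cyclisation of 3-(2-fluoroaryl)propan-1-olates to chromans, merged here in one flask. Ring C closes as a six-membered ring by attack of oxygen on an aromatic sp2 carbon (6-exo-trig with respect to the C8a–C8 π bond), helped by the gem-disubstitution at the spiro dithiane carbon. No stereocentre is created: the C–O bond at C2 is never broken, so the R epoxide is carried over as the 2S chromane, the descriptor changing by CIP priority only. The selectivity needed is attack at CH2 and not at the benzylic carbon; it is secured by the size of the 2-aryl-dithianyl anion and by DMPU, which takes Li+ off the epoxide oxygen and so disfavours benzylic ionisation. The methoxy groups at C5 and C7 are meta to C8a and act there as inductive acceptors, both positions ortho to fluorine are substituted so no aryne can form, and because C4 stays masked neither retro-aldol cleavage nor chalcone formation can erode C2.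

Step 8
Reactants: 14 (2S)-2-(3,4-dimethoxyphenyl)-5,7,8-trimethoxyspiro[chromane-4,2'-[1,3]dithiane]
Product: 15 (2S)-2-(3,4-dimethoxyphenyl)-5,7,8-trimethoxy-2,3-dihydro-4H-chromen-4-one
Conditions: PhI(OCOCF3)2, MeCN/H2O (9:1), 0 °C; then aq NaHCO3
Reagents that add atoms: water, O
Why: Oxidative dethioacetalisation with a trivalent iodine reagent, in which sulfur is activated at iodine, water adds to the thionium ion and the ketone is released without base, so that C2 (which could be lost only by base-induced ring opening to the chalcone) should not be touched.

**Compound list**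
1 | 5-fluorovanillin (3-fluoro-4-hydroxy-5-methoxybenzaldehyde) | COc1cc(C=O)cc(F)c1O | starting material
2 | 3-fluoro-4-hydroxy-5-methoxyphenyl formate | COc1cc(OC=O)cc(F)c1O | intermediate
3 | 2-fluoro-6-methoxybenzene-1,4-diol | COc1cc(O)cc(F)c1O | intermediate
4 | 1-fluoro-2,3,5-trimethoxybenzene | COc1cc(F)c(OC)c(OC)c1 | intermediate
5 | N-[(2-fluoro-3,4,6-trimethoxyphenyl)methylidene]-N-methylmethanaminium chloride | COc1cc(OC)c(C=[N+](C)C)c(F)c1OC.[Cl-] | intermediate
6 | 2-fluoro-3,4,6-trimethoxybenzaldehyde | COc1cc(OC)c(C=O)c(F)c1OC | intermediate
7 | propane-1,3-dithiol | SCCCS | starting material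
8 | 2-(2-fluoro-3,4,6-trimethoxyphenyl)-1,3-dithiane | COc1cc(OC)c(C2SCCCS2)c(F)c1OC | intermediate
9 | 2-chloro-1-(3,4-dimethoxyphenyl)ethan-1-one | COc1ccc(C(=O)CCl)cc1OC | starting material
10 | (1R)-2-chloro-1-(3,4-dimethoxyphenyl)ethan-1-ol | COc1ccc([C@@H](O)CCl)cc1OC | intermediate
11 | (2R)-2-(3,4-dimethoxyphenyl)oxirane | COc1ccc([C@@H]2CO2)cc1OC | intermediate
12 | [2-(2-fluoro-3,4,6-trimethoxyphenyl)-1,3-dithian-2-yl]lithium | COc1cc(OC)c(C2([Li])SCCCS2)c(F)c1OC | intermediate
13 | lithium (1S)-1-(3,4-dimethoxyphenyl)-2-[2-(2-fluoro-3,4,6-trimethoxyphenyl)-1,3-dithian-2-yl]ethan-1-olate | [Li+].COc1ccc([C@@H]([O-])CC2(SCCCS2)c3c(OC)cc(OC)c(OC)c3F)cc1OC | intermediate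
14 | (2S)-2-(3,4-dimethoxyphenyl)-5,7,8-trimethoxyspiro[chromane-4,2'-[1,3]dithiane] | COc1ccc([C@@H]2CC3(SCCCS3)c4c(OC)cc(OC)c(OC)c4O2)cc1OC | intermediate
15 | (2S)-2-(3,4-dimethoxyphenyl)-5,7,8-trimethoxy-2,3-dihydro-4H-chromen-4-one | COc1ccc([C@@H]2CC(=O)c3c(OC)cc(OC)c(OC)c3O2)cc1OC | target

**Count**
Total steps: 8. Longest linear sequence: 6 steps (steps 1, 2, 3, 4, 7, 8); the epoxide branch (steps 5 and 6) joins at step 7.

**Steps most likely to fail**

Step 7 (proposed new method). Fluoride displacement by the alkoxide on the donor-rich ring may be too slow, so that base-induced degradation of the dithiane or of unreacted epoxide takes over. The hindered carbanion may also open the oxirane sluggishly, giving time for lithium-assisted benzylic ionisation of the epoxide (rearrangement, attack at the wrong carbon, loss of enantiopurity). The fallback uses known chemistry only: the halide is changed and the aryl–oxygen bond is made by copper catalysis in a separate step. It sets out from epoxide 11 and dithiol 7, with ring A rebuilt from commercial 5-bromovanillin (3-bromo-4-hydroxy-5-methoxybenzaldehyde) by the operations of steps 1 to 4. Dakin oxidation should give 2-bromo-6-methoxybenzene-1,4-diol F1, methylation 1-bromo-2,3,5-trimethoxybenzene F2, Vilsmeier formylation 2-bromo-3,4,6-trimethoxybenzaldehyde F3, and thioacetalisation with 7 2-(2-bromo-3,4,6-trimethoxyphenyl)-1,3-dithiane F4. F4 is deprotonated with LiN(i-Pr)2 in THF (not n-BuLi, which would exchange the bromine), the anion opens 11 at CH2, and aqueous quench gives the isolated alcohol (1S)-2-[2-(2-bromo-3,4,6-trimethoxyphenyl)-1,3-dithian-2-yl]-1-(3,4-dimethoxyphenyl)ethan-1-ol F5. An intramolecular Ullmann-type etherification (CuI, 3,4,7,8-tetramethyl-1,10-phenanthroline, Cs2CO3, toluene, 110 °C) then forms O1–C8a without touching the C2–O bond and comes back to the route at 14.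

Step 3. The chloroiminium electrophile may react sluggishly with the fluorine-bearing ring, or attack in part at the carbon between the two methoxy groups. The fallback replaces direct formylation by halogenation and halogen–metal exchange. It sets out from 4: N-bromosuccinimide in MeCN at 0 °C should brominate para to the 3-methoxy group to give 2-bromo-3-fluoro-1,4,5-trimethoxybenzene F6, from which any regioisomer can be separated. Bromine–lithium exchange with n-BuLi in THF at −78 °C (kept cold so that the ortho-fluoro aryllithium does not lose LiF to an aryne) and quench with DMF comes back to the route at 6.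

Step 8. The iodine reagent may oxidise the two electron-rich rings or stop at sulfur oxidation without hydrolysis, and the trifluoroacetic acid formed may start acid-promoted opening of ring C. The fallback is non-oxidative, alkylative hydrolysis: it sets out from 14 and, with MeI and CaCO3 in MeCN/H2O at 45 °C (S-methylation to a sulfonium ion, hydrolysis of the thionium ion under buffered conditions), comes back to the route at 15 without any new compound (F0).

**Further compounds**
F1 | step 7 | 2-bromo-6-methoxybenzene-1,4-diol | COc1cc(O)cc(Br)c1O
F2 | step 7 | 1-bromo-2,3,5-trimethoxybenzene | COc1cc(Br)c(OC)c(OC)c1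
F3 | step 7 | 2-bromo-3,4,6-trimethoxybenzaldehyde | COc1cc(OC)c(C=O)c(Br)c1OC
F4 | step 7 | 2-(2-bromo-3,4,6-trimethoxyphenyl)-1,3-dithiane | COc1cc(OC)c(C2SCCCS2)c(Br)c1OC
F5 | step 7 | (1S)-2-[2-(2-bromo-3,4,6-trimethoxyphenyl)-1,3-dithian-2-yl]-1-(3,4-dimethoxyphenyl)ethan-1-ol | COc1ccc([C@@H](O)CC2(SCCCS2)c3c(OC)cc(OC)c(OC)c3Br)cc1OC
F6 | step 3 | 2-bromo-3-fluoro-1,4,5-trimethoxybenzene | COc1cc(OC)c(Br)c(F)c1OC
F0 | step 8 | none | none
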